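**Retrosynthetic overview** (labdane numbering: ring A = C1–C5, C10; ring B = C5–C10)
- Late disconnections: O13–Si, C8=C17 (titanium methylenation), and C9–C11 (alkylation of a C8 enone at C9 with iodide 6, made from (R)-linalool, which brings C13).
- Ring A is opened at C1–C2 and C3–C4: a decarboxylative radical [4+2] annulation of a ring-B redox-active ester with vinyl bromide, which supplies C2–C3 and the bromine on C3.
- Enabling feature: in ring B the exocyclic isopropylidene ketone C4=C5–C6=O sits next to the quaternary C10, which carries the CH2–CO2N(phthaloyl) arm. Loss of CO2 gives the C1 radical and the enone accepts the C3 radical at C4.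
- The C6 carbonyl is only an activating group: a Wharton transposition moves the oxygen to C8, where it steers the C9 alkylation and is finally replaced by C17.
- Stereocentres: C10 by copper-catalysed asymmetric conjugate methylation, C3, C5 and C9 relayed from it, C13 bought; ring B first, then ring A.

Key step: step 10

Remark: in step 6 the antipode of the phosphoramidite ligand is assumed to be the one that delivers methyl to the enone face giving (R)-11; the mirror-image ligand is equally available.

Step 1
Reactants: 1 (R)-linalool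
Product: 2 (3R)-3,7-dimethyl-3-(triethylsilyloxy)octa-1,6-diene
Conditions: Et3SiOTf, 2,6-lutidine, CH2Cl2, −78 to 0 °C
Reagents that add atoms: triethylsilyl trifluoromethanesulfonate, CC[Si](CC)(CC)OS(=O)(=O)C(F)(F)F
Why: Silyl triflate with a hindered pyridine base is the standard O-silylation of a tertiary allylic alcohol and protects O13 through the later enolate, hydride and titanium steps.

Step 2
Reactants: 2 (3R)-3,7-dimethyl-3-(triethylsilyloxy)octa-1,6-diene
Product: 3 (4R)-4-methyl-4-(triethylsilyloxy)hex-5-enal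
Conditions: O3 (1 equiv, indicator end-point), CH2Cl2, −78 °C; then Me2S
Reagents that add atoms: ozone, [O-][O+]=O
Why: Chemoselective ozonolysis, because ozone attacks the electron-rich trisubstituted alkene far faster than the hindered monosubstituted vinyl group.

Step 3
Reactants: 3 (4R)-4-methyl-4-(triethylsilyloxy)hex-5-enal
Product: 4 (4R)-4-methyl-4-(triethylsilyloxy)hex-5-enoic acid
Conditions: NaClO2, NaH2PO4, 2-methyl-2-butene, t-BuOH/H2O, 0 °C to rt
Reagents that add atoms: sodium chlorite, [Na+].[O-]Cl=O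
Why: Pinnick oxidation converts the aldehyde to the acid under buffered conditions that leave the vinyl group and the silyl ether untouched.

Step 4
Reactants: 4 (4R)-4-methyl-4-(triethylsilyloxy)hex-5-enoic acid
Product: 6 (3R)-5-iodo-3-methyl-3-(triethylsilyloxy)pent-1-ene, via Barton ester 5 (not isolated)
Conditions: 1-hydroxypyridine-2(1H)-thione, DCC, DMAP (cat.), CH2Cl2, dark, 0 °C to rt; then CHI3, hν (tungsten lamp), rt
Reagents that add atoms: iodoform, IC(I)I
Why: Barton decarboxylative iodination, in which the thiohydroxamate ester fragments to the primary radical that abstracts iodine from iodoform without touching C13.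

Step 5
Reactants: 7 3-ethoxycyclohex-2-en-1-one; 8 tert-butyl acetate
Product: 9 tert-butyl 2-(3-oxocyclohex-1-en-1-yl)acetate
Conditions: LDA, THF, −78 °C (8), then 7; then 1 M HCl, 0 °C
Reagents that add atoms: none
Why: Stork–Danheiser sequence, i.e. 1,2-addition of the ester enolate to the vinylogous ester followed by acid hydrolysis and elimination, which transposes the enone.

Step 6
Reactants: 9 tert-butyl 2-(3-oxocyclohex-1-en-1-yl)acetate
Product: 11 tert-butyl 2-[(1R)-1-methyl-3-(trimethylsilyloxy)cyclohex-2-en-1-yl]acetate, via aluminium enolate 10 (not isolated)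
Conditions: Me3Al, Cu(thiophene-2-carboxylate) (5 mol %), BINOL-derived bis(1-phenylethyl)amine phosphoramidite (10 mol %), Et2O, −30 °C; then Me3SiOTf, −30 to 0 °C
Reagents that add atoms: trimethylaluminium, C[Al](C)C; trimethylsilyl trifluoromethanesulfonate, C[Si](C)(C)OS(=O)(=O)C(F)(F)F
Why: Copper-catalysed asymmetric conjugate addition of Me3Al to a 3-substituted cyclohexenone should build the quaternary C10, its configuration set by the chiral copper–phosphoramidite complex, and silylation fixes the enolate regiospecifically towards C5.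

Step 7
Reactants: 11 tert-butyl 2-[(1R)-1-methyl-3-(trimethylsilyloxy)cyclohex-2-en-1-yl]acetate
Product: 13 tert-butyl 2-[(1R)-1-methyl-3-oxo-2-(propan-2-ylidene)cyclohexyl]acetate, via methoxy ketone 12 (not isolated)
Conditions: Me2C(OMe)2, Me3SiOTf (10 mol %), CH2Cl2, −78 °C; then DBU, rt to 40 °C
Reagents that add atoms: 2,2-dimethoxypropane, COC(C)(C)OC
Why: Mukaiyama-type addition of the silyl enol ether to the acetone-derived oxocarbenium ion, then E1cB loss of methanol, should place the conjugated isopropylidene group on C5 only.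

Step 8
Reactants: 13 tert-butyl 2-[(1R)-1-methyl-3-oxo-2-(propan-2-ylidene)cyclohexyl]acetate
Product: 14 2-[(1R)-1-methyl-3-oxo-2-(propan-2-ylidene)cyclohexyl]acetic acid
Conditions: CF3CO2H, CH2Cl2, 0 °C to rt
Reagents that add atoms: none
Why: Acidolysis of the tert-butyl ester through the tert-butyl cation frees the acid without base, so the strained enone is not deconjugated.

Step 9
Reactants: 14 2-[(1R)-1-methyl-3-oxo-2-(propan-2-ylidene)cyclohexyl]acetic acid
Product: 15 1,3-dioxoisoindolin-2-yl 2-[(1R)-1-methyl-3-oxo-2-(propan-2-ylidene)cyclohexyl]acetate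
Conditions: N-hydroxyphthalimide, N,N'-diisopropylcarbodiimide, DMAP (cat.), CH2Cl2, rt
Reagents that add atoms: N-hydroxyphthalimide, O=C1c2ccccc2C(=O)N1O
Why: Carbodiimide esterification gives the redox-active ester that releases the C1 radical on single-electron reduction.

Step 10
Reactants: 15 1,3-dioxoisoindolin-2-yl 2-[(1R)-1-methyl-3-oxo-2-(propan-2-ylidene)cyclohexyl]acetate; 16 vinyl bromide
Product: 18 (4aR,7R,8aS)-7-bromo-4a,8,8-trimethyloctahydronaphthalen-1(2H)-one, via C5-epimer mixture 17 (not isolated)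
Conditions: 16 (large excess, ca. 3 M), Ru(bpy)3(PF6)2 (1 mol %), Hantzsch ester (1.5 equiv), CH2Cl2, blue LEDs, 0 °C, sealed vessel; then DBU (cat.), rt
Reagents that add atoms: none
Why: Proposed new method: single-electron reduction of the N-acyloxyphthalimide by the photoreduced ruthenium complex gives, after loss of CO2 and phthalimide anion, the primary radical at C1; this adds to the CH2 terminus of vinyl bromide (C1–C2), the α-bromoalkyl radical at C3 closes on C4, the β-carbon of the C4=C5–C6=O enone (C3–C4), and the α-keto radical at C5 takes a hydrogen atom from the Hantzsch ester. The closest known reactions are decarboxylative Giese additions of redox-active esters, radical additions to vinyl halides and 6-endo radical cyclisations onto α-alkylidene ketones, here merged into one radical [4+2] annulation. Ring A closes in the 6-endo-trig mode, favoured by the enone polarisation and by the fully substituted C5, which disfavour 5-exo attack. C3 should be set in a chair-like transition state with bromine pseudo-equatorial, i.e. cis to the C10 methyl, and C5 under thermodynamic control, because DBU equilibrates the α-keto centre to the trans-fused decalone; both are relayed from C10. The step needs addition of the nucleophilic C1 radical to vinyl bromide ahead of premature reduction, and ring closure ahead of telomerisation; the large excess of vinyl bromide, the low steady-state radical concentration and the proximity of the strained electron-poor isopropylidene ketone are meant to secure this.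

Step 11
Reactants: 18 (4aR,7R,8aS)-7-bromo-4a,8,8-trimethyloctahydronaphthalen-1(2H)-one
Product: 19 (4aS,7R,8aS)-7-bromo-4a,8,8-trimethyl-4a,5,6,7,8,8a-hexahydronaphthalen-1(4H)-one
Conditions: IBX, DMSO, 70 °C
Reagents that add atoms: none
Why: IBX dehydrogenation of the ketone can only give the C7=C8 enone, because the other α-carbon (C5) has no β-hydrogen.

Step 12
Reactants: 19 (4aS,7R,8aS)-7-bromo-4a,8,8-trimethyl-4a,5,6,7,8,8a-hexahydronaphthalen-1(4H)-one
Product: 20 7,8-epoxide of 19 (labdane numbering 3R,5S,7R,8R,10S; oxirane oxygen on the face opposite the C10 methyl)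
Conditions: 30% aq. H2O2, NaOH (cat.), MeOH, 0 °C
Reagents that add atoms: hydrogen peroxide, OO
Why: Weitz–Scheffer nucleophilic epoxidation, in which hydroperoxide adds to C8 anti to the axial C10 methyl (the epoxide configuration is lost later).

Step 13
Reactants: 20 7,8-epoxide of 19
Product: 21 (2R,4aS,6R,8aS)-6-bromo-5,5,8a-trimethyl-1,2,4a,5,6,7,8,8a-octahydronaphthalen-2-ol
Conditions: N2H4·H2O, AcOH (cat.), MeOH, 0 °C to rt
Reagents that add atoms: none
Why: Wharton transposition, in which the epoxy hydrazone fragments with loss of N2 to the allylic alcohol, moving the oxygen from C6 to C8.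

Step 14
Reactants: 21 (2R,4aS,6R,8aS)-6-bromo-5,5,8a-trimethyl-1,2,4a,5,6,7,8,8a-octahydronaphthalen-2-ol
Product: 22 (4aS,6R,8aS)-6-bromo-5,5,8a-trimethyl-4a,5,6,7,8,8a-hexahydronaphthalen-2(1H)-one
Conditions: Dess–Martin periodinane, NaHCO3, CH2Cl2, rt
Reagents that add atoms: none
Why: Hypervalent-iodine oxidation of the allylic alcohol gives the C8 enone under neutral conditions that spare the bromide and the γ-centre C5.

Step 15
Reactants: 22 (4aS,6R,8aS)-6-bromo-5,5,8a-trimethyl-4a,5,6,7,8,8a-hexahydronaphthalen-2(1H)-one; 6 (3R)-5-iodo-3-methyl-3-(triethylsilyloxy)pent-1-ene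
Product: 23 (1R,4aS,6R,8aR)-6-bromo-5,5,8a-trimethyl-1-[(3R)-3-methyl-3-(triethylsilyloxy)pent-4-en-1-yl]-4a,5,6,7,8,8a-hexahydronaphthalen-2(1H)-one
Conditions: LDA, THF, −78 °C; then 6, DMPU, −78 to −20 °C
Reagents that add atoms: none
Why: Kinetic α'-deprotonation of the enone at C9 gives the cross-conjugated dienolate, whose SN2 alkylation should occur axially on the face opposite the axial C10 methyl, placing C11 trans to that methyl as in the target.

Step 16
Reactants: 23 (1R,4aS,6R,8aR)-6-bromo-5,5,8a-trimethyl-1-[(3R)-3-methyl-3-(triethylsilyloxy)pent-4-en-1-yl]-4a,5,6,7,8,8a-hexahydronaphthalen-2(1H)-one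
Product: 24 (1R,4aS,6R,8aR)-6-bromo-5,5,8a-trimethyl-1-[(3R)-3-methyl-3-(triethylsilyloxy)pent-4-en-1-yl]octahydronaphthalen-2(1H)-one
Conditions: [(Ph3P)CuH]6, H2O (2 equiv), THF/benzene, rt
Reagents that add atoms: none
Why: Conjugate reduction by the phosphine copper hydride touches only the C6=C7 enone bond and forms the enolate towards C7, so the vinyl group, the bromide and the C9 centre are left alone.

Step 17
Reactants: 24 (1R,4aS,6R,8aR)-6-bromo-5,5,8a-trimethyl-1-[(3R)-3-methyl-3-(triethylsilyloxy)pent-4-en-1-yl]octahydronaphthalen-2(1H)-one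
Product: 25 triethyl{[(3R)-5-[(1S,4aS,6R,8aS)-6-bromo-5,5,8a-trimethyl-2-methylidenedecahydronaphthalen-1-yl]-3-methylpent-1-en-3-yl]oxy}silane
Conditions: Cp2TiMe2, toluene, 70 °C, dark
Reagents that add atoms: dimethyltitanocene, [Ti+4].[CH3-].[CH3-].c1cc[cH-]c1.c1cc[cH-]c1
Why: Petasis methylenation through the titanium methylidene is non-basic, so the epimerisable axial C9 centre next to the hindered ketone is kept.

Step 18
Reactants: 25 triethyl{[(3R)-5-[(1S,4aS,6R,8aS)-6-bromo-5,5,8a-trimethyl-2-methylidenedecahydronaphthalen-1-yl]-3-methylpent-1-en-3-yl]oxy}silane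
Product: 26 (3R)-5-[(1S,4aS,6R,8aS)-6-bromo-5,5,8a-trimethyl-2-methylidenedecahydronaphthalen-1-yl]-3-methylpent-1-en-3-ol
Conditions: Bu4NF, AcOH (buffer), THF, 0 °C to rt
Reagents that add atoms: none
Why: Buffered fluoride desilylation frees the tertiary allylic alcohol without E2 loss of the equatorial bromide.

**Compound list**
1 | (R)-linalool | C=C[C@](C)(O)CCC=C(C)C | starting material
2 | (3R)-3,7-dimethyl-3-(triethylsilyloxy)octa-1,6-diene | C=C[C@](C)(O[Si](CC)(CC)CC)CCC=C(C)C | intermediate
3 | (4R)-4-methyl-4-(triethylsilyloxy)hex-5-enal | C=C[C@](C)(O[Si](CC)(CC)CC)CCC=O | intermediate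
4 | (4R)-4-methyl-4-(triethylsilyloxy)hex-5-enoic acid | C=C[C@](C)(O[Si](CC)(CC)CC)CCC(=O)O | intermediate
5 | 2-thioxopyridin-1(2H)-yl (4R)-4-methyl-4-(triethylsilyloxy)hex-5-enoate (Barton ester) | C=C[C@](C)(O[Si](CC)(CC)CC)CCC(=O)On1ccccc1=S | intermediate
6 | (3R)-5-iodo-3-methyl-3-(triethylsilyloxy)pent-1-ene | C=C[C@](C)(O[Si](CC)(CC)CC)CCI | intermediate
7 | 3-ethoxycyclohex-2-en-1-one | CCOC1=CC(=O)CCC1 | starting material
8 | tert-butyl acetate | CC(=O)OC(C)(C)C | starting material
9 | tert-butyl 2-(3-oxocyclohex-1-en-1-yl)acetate | CC(C)(C)OC(=O)CC1=CC(=O)CCC1 | intermediate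
10 | dimethylaluminium enolate of tert-butyl 2-(1-methyl-3-oxocyclohexyl)acetate | C[Al](C)OC1=C[C@@](C)(CC(=O)OC(C)(C)C)CCC1 | intermediate
11 | tert-butyl 2-[(1R)-1-methyl-3-(trimethylsilyloxy)cyclohex-2-en-1-yl]acetate | C[Si](C)(C)OC1=C[C@@](C)(CC(=O)OC(C)(C)C)CCC1 | intermediate
12 | tert-butyl 2-[(1R)-2-(2-methoxypropan-2-yl)-1-methyl-3-oxocyclohexyl]acetate (C2 epimers) | COC(C)(C)C1C(=O)CCC[C@]1(C)CC(=O)OC(C)(C)C | intermediate
13 | tert-butyl 2-[(1R)-1-methyl-3-oxo-2-(propan-2-ylidene)cyclohexyl]acetate | CC(C)=C1C(=O)CCC[C@]1(C)CC(=O)OC(C)(C)C | intermediate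
14 | 2-[(1R)-1-methyl-3-oxo-2-(propan-2-ylidene)cyclohexyl]acetic acid | CC(C)=C1C(=O)CCC[C@]1(C)CC(=O)O | intermediate
15 | 1,3-dioxoisoindolin-2-yl 2-[(1R)-1-methyl-3-oxo-2-(propan-2-ylidene)cyclohexyl]acetate | CC(C)=C1C(=O)CCC[C@]1(C)CC(=O)ON1C(=O)c2ccccc2C1=O | intermediate
16 | vinyl bromide (bromoethene) | C=CBr | starting material
17 | 7-bromo-4a,8,8-trimethyloctahydronaphthalen-1(2H)-one, (4aR,7R), mixture of epimers at C8a (labdane C5) | C1CCC(=O)C2C(C)(C)[C@H](Br)CC[C@]21C | intermediate
18 | (4aR,7R,8aS)-7-bromo-4a,8,8-trimethyloctahydronaphthalen-1(2H)-one (trans-fused; Br equatorial, cis to the angular methyl) | C1CCC(=O)[C@@H]2C(C)(C)[C@H](Br)CC[C@]21C | intermediate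
19 | (4aS,7R,8aS)-7-bromo-4a,8,8-trimethyl-4a,5,6,7,8,8a-hexahydronaphthalen-1(4H)-one | C1C=CC(=O)[C@@H]2C(C)(C)[C@H](Br)CC[C@]21C | intermediate
20 | 7,8-epoxide of 19 (labdane numbering 3R,5S,7R,8R,10S; oxygen anti to the angular methyl) | C1[C@H]3O[C@H]3C(=O)[C@@H]2C(C)(C)[C@H](Br)CC[C@]21C | intermediate
21 | (2R,4aS,6R,8aS)-6-bromo-5,5,8a-trimethyl-1,2,4a,5,6,7,8,8a-octahydronaphthalen-2-ol | C1[C@@H](O)C=C[C@@H]2C(C)(C)[C@H](Br)CC[C@]21C | intermediate
22 | (4aS,6R,8aS)-6-bromo-5,5,8a-trimethyl-4a,5,6,7,8,8a-hexahydronaphthalen-2(1H)-one | C1C(=O)C=C[C@@H]2C(C)(C)[C@H](Br)CC[C@]21C | intermediate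
23 | (1R,4aS,6R,8aR)-6-bromo-5,5,8a-trimethyl-1-[(3R)-3-methyl-3-(triethylsilyloxy)pent-4-en-1-yl]-4a,5,6,7,8,8a-hexahydronaphthalen-2(1H)-one | C=C[C@](C)(O[Si](CC)(CC)CC)CC[C@H]1C(=O)C=C[C@@H]2C(C)(C)[C@H](Br)CC[C@]21C | intermediate
24 | (1R,4aS,6R,8aR)-6-bromo-5,5,8a-trimethyl-1-[(3R)-3-methyl-3-(triethylsilyloxy)pent-4-en-1-yl]octahydronaphthalen-2(1H)-one | C=C[C@](C)(O[Si](CC)(CC)CC)CC[C@H]1C(=O)CC[C@@H]2C(C)(C)[C@H](Br)CC[C@]21C | intermediate
25 | triethyl{[(3R)-5-[(1S,4aS,6R,8aS)-6-bromo-5,5,8a-trimethyl-2-methylidenedecahydronaphthalen-1-yl]-3-methylpent-1-en-3-yl]oxy}silane | C=C[C@](C)(O[Si](CC)(CC)CC)CC[C@H]1C(=C)CC[C@@H]2C(C)(C)[C@H](Br)CC[C@]21C | intermediate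
26 | (3R)-5-[(1S,4aS,6R,8aS)-6-bromo-5,5,8a-trimethyl-2-methylidenedecahydronaphthalen-1-yl]-3-methylpent-1-en-3-ol | C=C[C@](C)(O)CC[C@H]1C(=C)CC[C@@H]2C(C)(C)[C@H](Br)CC[C@]21C | target

**Step count and risks**

Total: 18 steps. Longest linear sequence: 14 steps (steps 5 to 18); iodide 6 takes 4 steps (steps 1 to 4) and joins at step 15.

Step 10 is the most likely to fail. The C1 radical may be quenched by hydrogen-atom transfer before it adds to the poorly activated vinyl bromide, the α-bromo radical may telomerise before it cyclises, and facial control at C3 may be incomplete. The fallback sets out from acid 14 and uses known reaction types, with C2 taken from the acetic acid arm instead of from vinyl bromide. Acid 14 is converted with EtSH, DCC and DMAP into S-ethyl 2-[(1R)-1-methyl-3-oxo-2-(propan-2-ylidene)cyclohexyl]ethanethioate F1. Fukuyama reduction (Et3SiH, Pd on carbon) gives 2-[(1R)-1-methyl-3-oxo-2-(propan-2-ylidene)cyclohexyl]acetaldehyde F2. A Wittig reaction with bromomethylenetriphenylphosphorane gives (3R)-3-(3-bromoprop-2-en-1-yl)-3-methyl-2-(propan-2-ylidene)cyclohexan-1-one F3 as an E/Z mixture. An iron hydride hydrogen-atom-transfer reductive cyclisation (Fe(acac)3, PhSiH3, EtOH, 60 °C; then DBU) should then deliver hydrogen to C2 and generate the same α-bromo radical at C3, which closes 6-endo on C4. This comes back to the route at 18.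

Step 15 is the second risk. SN2 attack of the hindered cross-conjugated enolate on an unactivated primary iodide may be slow, and proton transfer would then erode the kinetic C9 configuration. The fallback sets out from 22 and uses an azaenolate, a far better nucleophile for such halides. Condensation with Me2NNH2 (cat. AcOH) gives the N,N-dimethylhydrazone of 22 F4. Metalation with LDA at C9 and alkylation with 6, again anti to the C10 methyl, gives the C9-alkylated N,N-dimethylhydrazone F5. Hydrolysis with aqueous Cu(OAc)2 comes back to the route at 23.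

Step 7 is the third risk. The neopentyl-type C5 nucleophile may fail to add to the ketal-derived cation or the adduct may revert, and the strained isopropylidene ketone may deconjugate. The fallback sets out from 11. MeLi in THF gives the lithium enolate, which is added to acetone at −78 °C to give tert-butyl 2-[(1R)-2-(2-hydroxypropan-2-yl)-1-methyl-3-oxocyclohexyl]acetate F6. Dehydration (MsCl, Et3N, then DBU) comes back to the route at 13.

Further compounds
F1 | step 10 | S-ethyl 2-[(1R)-1-methyl-3-oxo-2-(propan-2-ylidene)cyclohexyl]ethanethioate | CC(C)=C1C(=O)CCC[C@]1(C)CC(=O)SCC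
F2 | step 10 | 2-[(1R)-1-methyl-3-oxo-2-(propan-2-ylidene)cyclohexyl]acetaldehyde | CC(C)=C1C(=O)CCC[C@]1(C)CC=O
F3 | step 10 | (3R)-3-(3-bromoprop-2-en-1-yl)-3-methyl-2-(propan-2-ylidene)cyclohexan-1-one (E/Z mixture) | CC(C)=C1C(=O)CCC[C@]1(C)CC=CBr
F4 | step 15 | N,N-dimethylhydrazone of 22 | C1C(=NN(C)C)C=C[C@@H]2C(C)(C)[C@H](Br)CC[C@]21C
F5 | step 15 | C9-alkylated N,N-dimethylhydrazone (hydrazone of 23) | C=C[C@](C)(O[Si](CC)(CC)CC)CC[C@H]1C(=NN(C)C)C=C[C@@H]2C(C)(C)[C@H](Br)CC[C@]21C
F6 | step 7 | tert-butyl 2-[(1R)-2-(2-hydroxypropan-2-yl)-1-methyl-3-oxocyclohexyl]acetate (C2 epimers) | CC(C)(O)C1C(=O)CCC[C@]1(C)CC(=O)OC(C)(C)C
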